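**Strategy.** The route rests on the saturated γ-lactone (ring C): its quaternary carbon C5, which carries the methyl group and the tetrahydrofuran (ring B), is joined to the ring methylene C4 by a ring expansion. A methyl ketone on ring B, made from (R)-linalool by Sharpless epoxidation and cyclisation, takes up diphenylsulfonium cyclopropylide; the resulting oxaspiropentane rearranges under acid, a cyclopropane CH2 migrating to C5 to close a 2,2-disubstituted cyclobutanone in one operation. Baeyer–Villiger oxidation then inserts the lactone oxygen next to C5. Cross-metathesis of the ring B vinyl group with a butenolide-bearing 1,4-diene finishes the E-alkene. It exploits C5 being a carbinol carbon next to the ring B stereocentre, which directs the ylide face.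

Key step: step 4

Remark: the oxaspiropentane-to-cyclobutanone shift is taken to proceed with inversion at the migration terminus (CH2 enters anti to the departing oxygen); 3-bromofuran-2(5H)-one, cyclopropyldiphenylsulfonium tetrafluoroborate, pent-1-en-4-yne and enantiopure (R)-linalool are taken as catalogue compounds.

Locants used below: ring A = butenolide; ring B = oxolane (O1, C2 bearing ring C, C5 bearing CH3 and the alkenyl chain); ring C = γ-lactone (O1, C2 carbonyl, C3, C4, C5).

**Step 1**
Reactants: 1 (3R)-3,7-dimethylocta-1,6-dien-3-ol [(R)-linalool]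
Product: 2 (2E,6R)-2,6-dimethylocta-2,7-diene-1,6-diol
Conditions: SeO2 (cat.), tBuOOH, salicylic acid (cat.), CH2Cl2, 25 °C
Reagents that add atoms: tert-butyl hydroperoxide, CC(C)(C)OO (terminal oxidant); selenium dioxide, O=[Se]=O (catalytic oxygen carrier)
Why: Selenium dioxide allylic oxidation (ene reaction, then [2,3]-sigmatropic shift) should attack the trisubstituted alkene at its (E)-methyl group much faster than the vinyl group, giving the (E)-allylic alcohol without touching the carbinol stereocentre.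

**Step 2**
Reactants: 2 (2E,6R)-2,6-dimethylocta-2,7-diene-1,6-diol
Product: 4 (2S)-2-[(2R,5R)-5-ethenyl-5-methyloxolan-2-yl]propane-1,2-diol, via epoxy alcohol 3 (not isolated)
Conditions: Ti(OiPr)4 (0.2 equiv), L-(+)-diethyl tartrate, tBuOOH, 4 Å MS, CH2Cl2, −20 °C; then CSA (cat.), 0 °C
Reagents that add atoms: tert-butyl hydroperoxide, CC(C)(C)OO
Why: Sharpless asymmetric epoxidation of the (E)-2-methylallylic alcohol with L-(+)-tartrate should give the (2S,3S)-epoxide under reagent control (the tertiary vinyl carbinol is a poor substrate), and acid then promotes 5-exo-tet opening by the tertiary hydroxyl at the epoxide CH with inversion, which sets ring B C2 as (R), trans to the vinyl group.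

**Step 3**
Reactants: 4 (2S)-2-[(2R,5R)-5-ethenyl-5-methyloxolan-2-yl]propane-1,2-diol
Product: 5 1-[(2R,5R)-5-ethenyl-5-methyloxolan-2-yl]ethan-1-one
Conditions: NaIO4, THF/H2O, 0 → 25 °C
Reagents that add atoms: none
Why: Malaprade glycol cleavage of the primary/tertiary 1,2-diol excises formaldehyde and leaves the methyl ketone under neutral conditions that should not epimerise the α-alkoxy centre.

**Step 4**
Reactants: 5 1-[(2R,5R)-5-ethenyl-5-methyloxolan-2-yl]ethan-1-one
Product: 7 (2S)-2-[(2R,5R)-5-ethenyl-5-methyloxolan-2-yl]-2-methylcyclobutan-1-one, via oxaspiropentane 6 (not isolated)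
Conditions: cyclopropyldiphenylsulfonium tetrafluoroborate, NaCH2S(O)CH3, DME, −45 °C; 5, −45 → 0 °C; then 1 M aq. HBF4, Et2O, 0 → 25 °C
Reagents that add atoms: cyclopropyldiphenylsulfonium tetrafluoroborate, C1CC1[S+](c1ccccc1)c1ccccc1.F[B-](F)(F)F
Why: Diphenylsulfonium cyclopropylide adds to the ketone carbon (the future ring C C5) and the betaine closes by 3-exo-tet displacement of Ph2S to the oxaspiropentane 6; protonation of the epoxide oxygen then cleaves the C5–O bond while a cyclopropane CH2 (the future ring C C4) shifts from the spiro carbon to C5, a cyclopropylcarbinyl-to-cyclobutyl ring expansion that closes the cyclobutanone by the C5–C4 bond. The closest known reaction type is the sulfonium-ylide cyclobutanone annulation (oxaspiropentane–cyclobutanone rearrangement, a semipinacol 1,2-shift). The new quaternary centre is controlled by ring B C2: the non-chelated ylide should attack the Felkin–Anh/Cornforth face anti to the ring C2–O bond to give (2R)-6, and migration with inversion then puts the carbonyl carbon where the lactone oxygen must finally sit, so that step 5 delivers (S)-C5. The step needs facial selectivity in the addition, a migration that keeps pace with ionisation, and no epimerisation of the α-alkoxy ketone. These are expected from the absence of a chelating metal, from the destabilisation of a free cation at C5 by the neighbouring C–O bond, and from irreversible ylide generation at −45 °C. The regiochemistry of epoxide cleavage is fixed because only the tertiary cyclopropylcarbinyl C–O bond can ionise.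

**Step 5**
Reactants: 7 (2S)-2-[(2R,5R)-5-ethenyl-5-methyloxolan-2-yl]-2-methylcyclobutan-1-one
Product: 8 (5S)-5-[(2R,5R)-5-ethenyl-5-methyloxolan-2-yl]-5-methyloxolan-2-one
Conditions: 30% aq. H2O2, NaOH, MeOH, 0 °C; then aq. HCl
Reagents that add atoms: hydrogen peroxide, OO
Why: Baeyer–Villiger oxidation of the strained cyclobutanone by hydroperoxide anion, in which the quaternary carbon migrates with retention so that oxygen takes the place of the carbonyl carbon at C5; the nucleophilic oxidant should leave the vinyl group alone, and acidification recloses any hydroxy acid.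

**Step 6**
Reactants: 9 pent-1-en-4-yne
Product: 12 (3E)-4-methylhepta-3,6-dien-1-ol, via alkenylalane 10 (not isolated), via lithium alanate 11 (not isolated)
Conditions: Me3Al, Cp2ZrCl2 (0.25 equiv), CH2Cl2, 0 → 25 °C; evaporate, THF, n-BuLi, −30 °C; oxirane, −30 → 25 °C; aq. HCl
Reagents that add atoms: trimethylaluminium, C[Al](C)C; oxirane, C1CO1
Why: Zirconium-catalysed syn-carboalumination (Negishi methylalumination) of the terminal alkyne should set the trisubstituted (E)-alkene regio- and stereospecifically (the alkene is far less reactive), and the derived alkenylalanate opens oxirane with retention of geometry.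

**Step 7**
Reactants: 12 (3E)-4-methylhepta-3,6-dien-1-ol
Product: 13 (4E)-7-iodo-4-methylhepta-1,4-diene
Conditions: I2, PPh3, imidazole, CH2Cl2, 0 °C
Reagents that add atoms: iodine, II
Why: Appel-type iodination (Garegg–Samuelsson conditions) converts the primary homoallylic alcohol to the iodide by SN2 displacement of the oxyphosphonium group without touching either alkene.

**Step 8**
Reactants: 13 (4E)-7-iodo-4-methylhepta-1,4-diene; 14 3-bromofuran-2(5H)-one
Product: 16 3-[(3E)-4-methylhepta-3,6-dien-1-yl]furan-2(5H)-one, via alkylzinc iodide 15 (not isolated)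
Conditions: Zn dust, LiCl, THF, 40 °C; then 14, Pd(OAc)2 (2 mol %), SPhos (4 mol %), THF, 25 °C
Reagents that add atoms: none
Why: Direct zinc insertion into the primary iodide followed by Negishi cross-coupling at the sp2 C–Br bond of the α-bromobutenolide, a base-free sp3–sp2 coupling that should leave the acidic γ-CH2 of the butenolide and the skipped diene intact.

**Step 9**
Reactants: 8 (5S)-5-[(2R,5R)-5-ethenyl-5-methyloxolan-2-yl]-5-methyloxolan-2-one; 16 3-[(3E)-4-methylhepta-3,6-dien-1-yl]furan-2(5H)-one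
Product: 17 (5S)-5-methyl-5-[(2R,5R)-5-methyl-5-[(1E,4E)-4-methyl-7-(2-oxo-2,5-dihydrofuran-3-yl)hepta-1,4-dien-1-yl]oxolan-2-yl]oxolan-2-one (target)
Conditions: second-generation Hoveyda–Grubbs catalyst RuCl2(H2IMes)(=CH-C6H4-2-OiPr) (10 mol %), 16 (3 equiv), CH2Cl2, 40 °C
Reagents that add atoms: none
Why: Olefin cross-metathesis between the terminal alkene of 16 and the vinyl group on the fully substituted ring B carbon of 8, which cannot homodimerise; the bulky allylic quaternary centre should enforce the E-alkene, and the trisubstituted and butenolide alkenes are too hindered or electron-poor to take part.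

**Compound list**

1 | (3R)-3,7-dimethylocta-1,6-dien-3-ol, (R)-linalool | C=C[C@](C)(O)CCC=C(C)C | starting material
2 | (2E,6R)-2,6-dimethylocta-2,7-diene-1,6-diol | C=C[C@](C)(O)CC/C=C(\C)CO | intermediate
3 | [(2S,3S)-3-[(3R)-3-hydroxy-3-methylpent-4-en-1-yl]-2-methyloxiran-2-yl]methanol | C=C[C@](C)(O)CC[C@@H]1O[C@@]1(C)CO | intermediate
4 | (2S)-2-[(2R,5R)-5-ethenyl-5-methyloxolan-2-yl]propane-1,2-diol | C=C[C@@]1(C)CC[C@H]([C@@](C)(O)CO)O1 | intermediate
5 | 1-[(2R,5R)-5-ethenyl-5-methyloxolan-2-yl]ethan-1-one | C=C[C@@]1(C)CC[C@H](C(C)=O)O1 | intermediate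
6 | (2R)-2-[(2R,5R)-5-ethenyl-5-methyloxolan-2-yl]-2-methyl-1-oxaspiro[2.2]pentane | C=C[C@@]1(C)CC[C@H]([C@@]2(C)OC23CC3)O1 | intermediate
7 | (2S)-2-[(2R,5R)-5-ethenyl-5-methyloxolan-2-yl]-2-methylcyclobutan-1-one | C=C[C@@]1(C)CC[C@H]([C@]2(C)CCC2=O)O1 | intermediate
8 | (5S)-5-[(2R,5R)-5-ethenyl-5-methyloxolan-2-yl]-5-methyloxolan-2-one | C=C[C@@]1(C)CC[C@H]([C@]2(C)CCC(=O)O2)O1 | intermediate
9 | pent-1-en-4-yne | C=CCC#C | starting material
10 | dimethyl[(1E)-2-methylpenta-1,4-dien-1-yl]alumane | C=CC/C(C)=C/[Al](C)C | intermediate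
11 | lithium butyl(dimethyl)[(1E)-2-methylpenta-1,4-dien-1-yl]aluminate | [Li+].C=CC/C(C)=C/[Al-](C)(C)CCCC | intermediate
12 | (3E)-4-methylhepta-3,6-dien-1-ol | C=CC/C(C)=C/CCO | intermediate
13 | (4E)-7-iodo-4-methylhepta-1,4-diene | C=CC/C(C)=C/CCI | intermediate
14 | 3-bromofuran-2(5H)-one | O=C1OCC=C1Br | starting material
15 | iodo[(3E)-4-methylhepta-3,6-dien-1-yl]zinc | C=CC/C(C)=C/CC[Zn]I | intermediate
16 | 3-[(3E)-4-methylhepta-3,6-dien-1-yl]furan-2(5H)-one | C=CC/C(C)=C/CCC1=CCOC1=O | intermediate
17 | (5S)-5-methyl-5-[(2R,5R)-5-methyl-5-[(1E,4E)-4-methyl-7-(2-oxo-2,5-dihydrofuran-3-yl)hepta-1,4-dien-1-yl]oxolan-2-yl]oxolan-2-one | C/C(=C\CCC1=CCOC1=O)C/C=C/[C@@]1(C)CC[C@H]([C@]2(C)CCC(=O)O2)O1 | target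

**Step count and risks**

Total step count: 9 (steps 1–5 to lactone 8, steps 6–8 to butenolide 16, step 9 to join them).
Longest linear sequence: 6 steps (1 → 2 → 4 → 5 → 7 → 8 → 17).

Steps most likely to fail:

1. Step 4. What may go wrong is poor facial selectivity in the ylide addition, epimerisation of the α-alkoxy ketone by the basic ylide, or loss of stereospecificity if the C5–O bond ionises fully before the CH2 migrates. The fallback sets out from 4 and comes back at 7, and takes the C5 configuration from the Sharpless-set tertiary carbinol instead of from a facial selection. The primary hydroxyl of 4 would be oxidised (TEMPO cat., PhI(OAc)2, MeCN/H2O) to (2R)-2-[(2R,5R)-5-ethenyl-5-methyloxolan-2-yl]-2-hydroxypropanoic acid F1 and esterified (Me3SiCHN2, MeOH/PhMe) to methyl (2R)-2-[(2R,5R)-5-ethenyl-5-methyloxolan-2-yl]-2-hydroxypropanoate F2. Kulinkovich cyclopropanation (EtMgBr in excess, Ti(OiPr)4, THF, the tertiary hydroxyl carried as its magnesium alkoxide) would give 1-[(1R)-1-[(2R,5R)-5-ethenyl-5-methyloxolan-2-yl]-1-hydroxyethyl]cyclopropan-1-ol F3. Acid (TsOH cat., or BF3·OEt2, CH2Cl2, −78 °C) would then ionise the tertiary carbinol with anti migration of a cyclopropane CH2, a pinacol-type ring expansion that again closes the ring through the C5–C4 bond and should give 7. No basic step touches the epimerisable ring B centre.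

2. Step 9. What may go wrong is slow turnover at the hindered vinyl group, with the diene partner consumed by self-metathesis and by double-bond migration in its skipped diene. The fallback sets out from 8 and comes back at 17, replacing metathesis by a carbonyl olefination.
   - Ozonolysis of 8 (O3, CH2Cl2/MeOH, −78 °C; PPh3) would give (2R,5R)-2-methyl-5-[(2S)-2-methyl-5-oxooxolan-2-yl]oxolane-2-carbaldehyde F4.
   - The sulfone partner would come from but-3-yn-1-ol: methylalumination (Me3Al, Cp2ZrCl2 cat.) to dimethylaluminium (3E)-4-(dimethylalumanyl)-3-methylbut-3-en-1-olate F5, coupling with vinyl bromide (Pd(PPh3)4, ZnCl2) to (3E)-3-methylhexa-3,5-dien-1-ol F6, Mitsunobu reaction with 1-phenyl-1H-tetrazole-5-thiol (PPh3, DIAD) to 5-{[(3E)-3-methylhexa-3,5-dien-1-yl]sulfanyl}-1-phenyl-1H-tetrazole F7, and oxidation ((NH4)6Mo7O24 cat., H2O2, EtOH) to 5-{[(3E)-3-methylhexa-3,5-dien-1-yl]sulfonyl}-1-phenyl-1H-tetrazole F8.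
   - Julia–Kocienski olefination of F4 with F8 (KN(SiMe3)2, DME, −60 → 25 °C) should give (5S)-5-methyl-5-{(2R,5R)-5-methyl-5-[(1E,4E)-4-methylhepta-1,4,6-trien-1-yl]oxolan-2-yl}oxolan-2-one F9.
   - Hydroboration of the terminal diene alkene with 9-BBN would give the B-alkyl-9-borabicyclo[3.3.1]nonane F10, and Suzuki–Miyaura coupling with 14 (Pd(dppf)Cl2, AsPh3, Cs2CO3, DMF/H2O, 25 °C) would give 17.

3. Step 8. What may go wrong is sluggish zinc insertion or transmetalation, with protodemetalation of the zinc reagent and reduction of the bromobutenolide. The fallback sets out from 13 and comes back at 16, building the butenolide by enolate alkylation and sulfoxide elimination. 3-Bromooxolan-2-one and thiophenol (Et3N, CH2Cl2) would give 3-(phenylsulfanyl)oxolan-2-one F11. Its lithium enolate (LiN(iPr)2, THF/HMPA, −78 °C) would be alkylated with 13 to 3-[(3E)-4-methylhepta-3,6-dien-1-yl]-3-(phenylsulfanyl)oxolan-2-one F12. Oxidation (mCPBA, 1 equiv, CH2Cl2, −78 °C) would give 3-(benzenesulfinyl)-3-[(3E)-4-methylhepta-3,6-dien-1-yl]oxolan-2-one F13, and thermal syn-elimination (toluene, CaCO3, 110 °C) towards the ring CH2 would give 16.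

Further compounds
F1 | step 4 | (2R)-2-[(2R,5R)-5-ethenyl-5-methyloxolan-2-yl]-2-hydroxypropanoic acid | C=C[C@@]1(C)CC[C@H]([C@@](C)(O)C(=O)O)O1
F2 | step 4 | methyl (2R)-2-[(2R,5R)-5-ethenyl-5-methyloxolan-2-yl]-2-hydroxypropanoate | C=C[C@@]1(C)CC[C@H]([C@@](C)(O)C(=O)OC)O1
F3 | step 4 | 1-[(1R)-1-[(2R,5R)-5-ethenyl-5-methyloxolan-2-yl]-1-hydroxyethyl]cyclopropan-1-ol | C=C[C@@]1(C)CC[C@H]([C@@](C)(O)C2(O)CC2)O1
F4 | step 9 | (2R,5R)-2-methyl-5-[(2S)-2-methyl-5-oxooxolan-2-yl]oxolane-2-carbaldehyde | O=C[C@@]1(C)CC[C@H]([C@]2(C)CCC(=O)O2)O1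
F5 | step 9 | dimethylaluminium (3E)-4-(dimethylalumanyl)-3-methylbut-3-en-1-olate | C[Al](C)OCC/C(C)=C/[Al](C)C
F6 | step 9 | (3E)-3-methylhexa-3,5-dien-1-ol | OCC/C(C)=C/C=C
F7 | step 9 | 5-{[(3E)-3-methylhexa-3,5-dien-1-yl]sulfanyl}-1-phenyl-1H-tetrazole | c1ccccc1-n1nnnc1SCC/C(C)=C/C=C
F8 | step 9 | 5-{[(3E)-3-methylhexa-3,5-dien-1-yl]sulfonyl}-1-phenyl-1H-tetrazole | c1ccccc1-n1nnnc1S(=O)(=O)CC/C(C)=C/C=C
F9 | step 9 | (5S)-5-methyl-5-{(2R,5R)-5-methyl-5-[(1E,4E)-4-methylhepta-1,4,6-trien-1-yl]oxolan-2-yl}oxolan-2-one | C=C/C=C(C)/C/C=C/[C@@]1(C)CC[C@H]([C@]2(C)CCC(=O)O2)O1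
F10 | step 9 | 9-{(3E,6E)-4-methyl-7-[(2R,5R)-2-methyl-5-[(2S)-2-methyl-5-oxooxolan-2-yl]oxolan-2-yl]hepta-3,6-dien-1-yl}-9-borabicyclo[3.3.1]nonane | B1(C2CCCC1CCC2)CC/C=C(C)/C/C=C/[C@@]3(C)CC[C@H]([C@]4(C)CCC(=O)O4)O3
F11 | step 8 | 3-(phenylsulfanyl)oxolan-2-one | O=C1OCCC1Sc1ccccc1
F12 | step 8 | 3-[(3E)-4-methylhepta-3,6-dien-1-yl]-3-(phenylsulfanyl)oxolan-2-one | C=CC/C(C)=C/CCC1(Sc2ccccc2)CCOC1=O
F13 | step 8 | 3-(benzenesulfinyl)-3-[(3E)-4-methylhepta-3,6-dien-1-yl]oxolan-2-one | C=CC/C(C)=C/CCC1(S(=O)c2ccccc2)CCOC1=O
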